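**Plan**

- Retrosynthesis: the target is first tautomerised back to its redox isomer 8, a 2‑quinonylchroman‑4‑one (C2–H, C3–H2, ring B as quinone). The C2–C1' bond is then cut to a chroman‑4‑on‑2‑yl radical (from acid 6) and 2,3‑dimethoxy‑1,4‑benzoquinone 7. Acid 6 goes back through chromone acid 5 (cuts O1–C2 and C2–C3) to acetophenone 1 and diethyl oxalate 2.
- Enabling feature: ring B carries OH at C2' and C5' (para), OMe at C3'/C4' and H at C6'. It is therefore the hydroquinone of 7, bonded through one of the two equivalent CH carbons of 7 to C2 of the pyranone. The quinone serves as radical acceptor and then as internal oxidant for C2–H/C3–H.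
- Forward: ring C is built on ring A (Claisen condensation, cyclodehydration), C2=C3 is hydrogenated, and the C2 carboxyl group is used as a traceless radical precursor to join ring B as the quinone. A redox‑neutral isomerisation then installs C2=C3 and the free hydroquinone. No protecting group is used.
- Stereochemistry (remark on the chemistry): the target has no stereocenter and no hindered axis, so nothing has to be controlled. C2 of 6 and 8 is deliberately racemic and is erased in steps 3 and 4.

Key step: step 3

**Route**

Step 1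
Reactants: 1 1‑(2,6‑dihydroxy‑4‑methoxyphenyl)ethan‑1‑one; 2 diethyl oxalate
Product: 5 5‑hydroxy‑7‑methoxy‑4‑oxo‑4H‑chromene‑2‑carboxylic acid, via diketo ester 3 (not isolated), via chromone ethyl ester 4 (not isolated)
Conditions: NaOEt (4 equiv), EtOH, reflux; then conc. HCl/AcOH/H2O, reflux
Reagents that add atoms: water, O
Why: Crossed Claisen condensation of the methyl ketone enolate with the non‑enolisable oxalate, then acid‑catalysed cyclodehydration of the 2'‑hydroxy‑1,3‑diketo ester and ester hydrolysis in the same acid (classical chromone‑2‑carboxylic acid synthesis); the two equivalent phenols of 1 make either ring closure give the same 5‑hydroxychromone.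

Step 2
Reactants: 5 5‑hydroxy‑7‑methoxy‑4‑oxo‑4H‑chromene‑2‑carboxylic acid
Product: 6 5‑hydroxy‑7‑methoxy‑4‑oxochromane‑2‑carboxylic acid (racemic)
Conditions: H2 (1–3 bar), 10% Pd/C, THF/AcOH, rt, stopped after 1 equiv H2
Reagents that add atoms: none
Why: Heterogeneous catalytic hydrogenation should saturate the carboxyl‑activated C2=C3 bond while the hydrogen‑bonded, trioxygenated aryl ketone at C4 resists reduction at low pressure; the new C2 stereocenter forms racemic, which is intended because it is destroyed in steps 3 and 4.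

Step 3
Reactants: 6 5‑hydroxy‑7‑methoxy‑4‑oxochromane‑2‑carboxylic acid (racemic); 7 2,3‑dimethoxy‑1,4‑benzoquinone (2 equiv)
Product: 8 2‑(4,5‑dimethoxy‑3,6‑dioxocyclohexa‑1,4‑dien‑1‑yl)‑5‑hydroxy‑7‑methoxychroman‑4‑one (racemic)
Conditions: AgNO3 (0.2 equiv), (NH4)2S2O8 (1.5 equiv, slow addition), MeCN/H2O 1:1, 65 °C
Reagents that add atoms: none
Why: Ag(I)/peroxodisulfate generates Ag(II), which oxidises the carboxylate of 6; loss of CO2 leaves the chroman‑4‑on‑2‑yl radical, a secondary α‑aryloxy radical made nucleophilic by the O1 lone pair, which adds to the electron‑poor quinone 7 at C5/C6 (the only unsubstituted ring carbons, equivalent by symmetry), and the adduct radical is oxidised and deprotonated back to the quinone level to give 8. The closest known reaction type is the silver–peroxodisulfate decarboxylative alkylation of quinones (Jacobsen–Torssell alkylation, Minisci‑type), established for α‑alkoxy acids and for 2,3‑dimethoxybenzoquinones. No ring is closed. No stereocenter has to be controlled: C2 of racemic 6 becomes a planar radical, 8 forms racemic, and step 4 makes this carbon sp2. The step needs radical capture to outrun oxidation of the radical to the oxocarbenium ion (which would end as the 2‑unsubstituted chromone) and needs monoalkylation; excess 7 at high concentration and slow addition of the oxidant should secure both, and the methoxy groups block C2/C3 of 7. The 5‑OH is hydrogen‑bonded to C4=O on an acyl‑deactivated ring, which should keep ring A out of the oxidation.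

Step 4
Reactants: 8 2‑(4,5‑dimethoxy‑3,6‑dioxocyclohexa‑1,4‑dien‑1‑yl)‑5‑hydroxy‑7‑methoxychroman‑4‑one (racemic)
Product: 10 5‑hydroxy‑7‑methoxy‑2‑(2,5‑dihydroxy‑3,4‑dimethoxyphenyl)‑4H‑chromen‑4‑one (target), via ortho‑quinone methide tautomer 9 (not isolated)
Conditions: Et3N (0.2 equiv), degassed THF, rt to 40 °C, Ar; then AcOH; work‑up under Ar with a dilute aq. Na2S2O4 wash
Reagents that add atoms: none
Why: Proposed new method: the base should remove C2–H, which is γ to the C5' quinone carbonyl through C1'=C6' and α to O1, to give the ortho‑quinone methide 9 (C2=C1' exocyclic); its C3–H, α to C4=O and vinylogous to C2'=O, should then be lost with protonation on O2', so ring B aromatises to the hydroquinone and C2=C3 appears; the double prototropic shift is redox‑neutral within the molecule, is driven by aromatisation of ring B and conjugation of the chromone, and any quinone/hydroquinone exchange between molecules is self‑correcting because only 8 can isomerise; the closest known reaction types are the acid‑ or base‑mediated redox isomerisation of 2‑(1‑hydroxyalkyl)‑1,4‑quinones to 2‑acylhydroquinones and the amine‑mediated ortho‑quinone methide formation from alkylquinones (as in chromenol formation from prenylquinones).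

**Compound list**

1 | 1‑(2,6‑dihydroxy‑4‑methoxyphenyl)ethan‑1‑one (2',6'‑dihydroxy‑4'‑methoxyacetophenone) | CC(=O)c1c(O)cc(OC)cc1O | starting material
2 | diethyl oxalate | CCOC(=O)C(=O)OCC | starting material
3 | ethyl 4‑(2,6‑dihydroxy‑4‑methoxyphenyl)‑2,4‑dioxobutanoate (diketo ester) | CCOC(=O)C(=O)CC(=O)c1c(O)cc(OC)cc1O | intermediate
4 | ethyl 5‑hydroxy‑7‑methoxy‑4‑oxo‑4H‑chromene‑2‑carboxylate (chromone ethyl ester) | CCOC(=O)c1cc(=O)c2c(O)cc(OC)cc2o1 | intermediate
5 | 5‑hydroxy‑7‑methoxy‑4‑oxo‑4H‑chromene‑2‑carboxylic acid | COc1cc(O)c2c(=O)cc(C(=O)O)oc2c1 | intermediate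
6 | 5‑hydroxy‑7‑methoxy‑4‑oxochromane‑2‑carboxylic acid, racemic at C2 | COc1cc(O)c2c(c1)OC(C(=O)O)CC2=O | intermediate
7 | 2,3‑dimethoxy‑1,4‑benzoquinone | COC1=C(OC)C(=O)C=CC1=O | starting material
8 | 2‑(4,5‑dimethoxy‑3,6‑dioxocyclohexa‑1,4‑dien‑1‑yl)‑5‑hydroxy‑7‑methoxychroman‑4‑one, racemic at C2 | COc1cc(O)c2c(c1)OC(CC2=O)C1=CC(=O)C(OC)=C(OC)C1=O | intermediate
9 | 2‑(3‑hydroxy‑4,5‑dimethoxy‑6‑oxocyclohexa‑2,4‑dien‑1‑ylidene)‑5‑hydroxy‑7‑methoxychroman‑4‑one (ortho‑quinone methide tautomer; exocyclic alkene geometry not defined, both isomers converge) | COc1cc(O)c2c(c1)OC(CC2=O)=C1C=C(O)C(OC)=C(OC)C1=O | intermediate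
10 | 5‑hydroxy‑7‑methoxy‑2‑(2,5‑dihydroxy‑3,4‑dimethoxyphenyl)‑4H‑chromen‑4‑one (achiral) | COc1cc(O)c2c(=O)cc(-c3cc(O)c(OC)c(OC)c3O)oc2c1 | target

**Step count and risks**

Total step count: 4. Longest linear sequence: 4 steps (1 → 5 → 6 → 8 → 10); quinone 7 enters at step 3.

Steps most likely to fail:

1. Step 4 (proposed new method). The prototropic shift may stall or be diverted: base‑induced retro‑oxa‑Michael opening of ring C, or redox exchange between quinone and hydroquinone followed by air oxidation, would leave a mixture of oxidation levels. The fallback sets out from 8 and uses an external oxidant in place of the internal one. Dehydrogenation of the chromanone ring with I2 in DMSO at 110 °C, the standard flavanone‑to‑flavone oxidation, should give 2‑(4,5‑dimethoxy‑3,6‑dioxocyclohexa‑1,4‑dien‑1‑yl)‑5‑hydroxy‑7‑methoxy‑4H‑chromen‑4‑one F1. Reduction of its quinone ring with aqueous Na2S2O4 in EtOAc should return to the route at 10.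

2. Step 3 (key step). The α‑aryloxy radical may be oxidised to the oxocarbenium ion before it is trapped, ring A may be attacked by the oxidant, or the product quinone may be alkylated a second time. The fallback sets out from 1 and makes the C2–C1' bond part of a purchased aldehyde. Claisen–Schmidt condensation of 1 with 2,3,4,5‑tetramethoxybenzaldehyde (KOH, EtOH, rt) should give (E)‑1‑(2,6‑dihydroxy‑4‑methoxyphenyl)‑3‑(2,3,4,5‑tetramethoxyphenyl)prop‑2‑en‑1‑one F2. Oxidative cyclisation with catalytic I2 in DMSO at 120 °C should give 5‑hydroxy‑7‑methoxy‑2‑(2,3,4,5‑tetramethoxyphenyl)‑4H‑chromen‑4‑one F3. Oxidative demethylation of the para‑dimethoxy pair with ceric ammonium nitrate (MeCN/H2O, 0 °C) should give the quinonyl flavone F1 described above, and aqueous Na2S2O4 should reduce it, returning to the route at 10.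

3. Step 2. Hydrogenation may run on to loss of the C4 carbonyl, or may stall on the pyranone double bond. The fallback sets out from 1 and builds the saturated ring directly, bypassing 5. Acid‑promoted aldol condensation of 1 with glyoxylic acid monohydrate (AcOH, cat. TsOH, 100 °C) should give (E)‑4‑(2,6‑dihydroxy‑4‑methoxyphenyl)‑4‑oxobut‑2‑enoic acid F4. Its 6‑endo oxa‑Michael ring closure in aqueous NaHCO3 at rt, then acidification, should return to the route at 6.

**Further compounds**

F1 | step 4 | 2‑(4,5‑dimethoxy‑3,6‑dioxocyclohexa‑1,4‑dien‑1‑yl)‑5‑hydroxy‑7‑methoxy‑4H‑chromen‑4‑one | COc1cc(O)c2c(=O)cc(C3=CC(=O)C(OC)=C(OC)C3=O)oc2c1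
F2 | step 3 | (E)‑1‑(2,6‑dihydroxy‑4‑methoxyphenyl)‑3‑(2,3,4,5‑tetramethoxyphenyl)prop‑2‑en‑1‑one | COc1cc(O)c(C(=O)/C=C/c2cc(OC)c(OC)c(OC)c2OC)c(O)c1
F3 | step 3 | 5‑hydroxy‑7‑methoxy‑2‑(2,3,4,5‑tetramethoxyphenyl)‑4H‑chromen‑4‑one | COc1cc(O)c2c(=O)cc(-c3cc(OC)c(OC)c(OC)c3OC)oc2c1
F4 | step 2 | (E)‑4‑(2,6‑dihydroxy‑4‑methoxyphenyl)‑4‑oxobut‑2‑enoic acid | COc1cc(O)c(C(=O)/C=C/C(=O)O)c(O)c1
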